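The seven-membered ring (C1, C5–C10) is read as a benzene ring, C5–C10, that already carries O6 and O9 (para to each other) and the C8 methyl group, with C1 slipped into its C5–C10 bond. The route rests on disconnecting C1–C5 and C1–C10. A copper carbene at C1, tethered through C2(=O)–C3–C4, cyclopropanates the C5–C10 edge and the norcaradiene opens, so cyclopentanone, cycloheptatriene and quaternary C1 arise in one operation. The precursor is an enantiopure α-methyl α-diazoketone in which one di-tert-butylsilylene clamps the C4 carbinol oxygen to the ortho phenol oxygen O6. Only one arene face is then reachable, and C6 (fluoride) and C9 (acid) are later unmasked separately.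

Key step: step 7

**Remarks before the steps**
- **Numbering** (used for all compounds, open-chain ones by anticipation): C1 quaternary C–CH3; C2, C3 ring CH2; C4 C(OH)(iPr); C5 ring-fusion CH; C6 CH–O-acyl; C7=C8(CH3); C9 CH–OH; C10 CH2. O4, O6 and O9 are the oxygens on those carbons. α is the face of the C1 methyl group.
- **Target check:** 1R,4R,5S,6S,9R. The C1-CH3, 4-OH and 9-OH lie on the α face. H5, isopropyl and the 6-O-acyl group lie on the β face (trans-fused).
- **Why O6 is silylated, not methylated:** after ring expansion C4–O4 is allylic to the C5=C6 enol ether, which makes it a vinylogous ketal. Aqueous acid would ionise it and give the transposed C4=C5–C6=O enone with loss of O4. Fluoride therefore releases C6, and only the C9 methyl enol ether is left for acid.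
- **Why C2 is removed by an anionic method:** a C2 radical next to C1 of a cycloheptatriene/norcaradiene pair could rearrange by cyclopropylcarbinyl opening or vinyl shift.
- **Why the phenol directs the allylation:** an ortho-substituted aryl isopropyl ketone gives a size-based allylation catalyst little to distinguish.
- **Assumption:** the (S,S) antipode of allylsilane 4 is taken to attack the Si face of ketone 3 (giving 4R); both antipodes are commercial, and the other one is used if 5 proves to have the opposite configuration.

**Step 1**
Reactants: 1 2,5-dimethoxytoluene; 2 isobutyryl chloride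
Product: 3 1-(2-hydroxy-5-methoxy-4-methylphenyl)-2-methylpropan-1-one
Conditions: AlCl3 (2.5 equiv), CH2Cl2, 0 °C → reflux; cold aq HCl work-up
Reagents that add atoms: none
Why: Friedel–Crafts acylation should go para to the methyl group (the only unhindered activated site), and excess AlCl3 should then cleave only the methoxy group chelated to the new ketone, uncovering the phenol that steps 2 and 3 need.

**Step 2**
Reactants: 3; 4 (3aS,7aS)-2-allyl-1,3-bis(4-bromobenzyl)-2-chlorooctahydro-1H-1,3,2-benzodiazasilole
Product: 5 2-[(3R)-3-hydroxy-2-methylhex-5-en-3-yl]-4-methoxy-5-methylphenol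
Conditions: 4 (1.5 equiv), CH2Cl2, 23 → 40 °C; aqueous work-up (NaHCO3 wash)
Reagents that add atoms: none
Why: In this phenol-directed asymmetric allylation with a strained chiral allylchlorosilane, a reaction type established for hindered 2-hydroxyaryl ketones including branched alkyl ones, the phenol displaces chloride at silicon, the bound ketone is activated intramolecularly and allyl is transferred through a closed chair-like transition state, so the diamine backbone sets C4 as R by Si-face attack.

**Step 3**
Reactants: 5
Product: 6 (4R)-4-allyl-2,2-di-tert-butyl-4-isopropyl-6-methoxy-7-methyl-4H-1,3,2-benzodioxasiline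
Conditions: tBu2Si(OTf)2 (1.2 equiv), 2,6-lutidine (3 equiv), CH2Cl2, 0 °C → rt
Reagents that add atoms: di-tert-butylsilyl bis(trifluoromethanesulfonate), CC(C)(C)[Si](OS(=O)(=O)C(F)(F)F)(OS(=O)(=O)C(F)(F)F)C(C)(C)C
Why: In this cyclic silylene protection the phenol should be silylated first and the hindered tertiary carbinol then closes a six-membered ring intramolecularly, so one reagent masks both oxygens, keeps O4 a poor donor toward a carbene and fixes the C4–C5 rotamer.

**Step 4**
Reactants: 6
Product: 7 2-[(4R)-2,2-di-tert-butyl-4-isopropyl-6-methoxy-7-methyl-4H-1,3,2-benzodioxasilin-4-yl]acetaldehyde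
Conditions: OsO4 (2 mol %), NaIO4 (4 equiv), 2,6-lutidine, dioxane/H2O 3:1, rt
Reagents that add atoms: sodium periodate (oxygen relayed through OsO4), [Na+].[O-]I(=O)(=O)=O
Why: Lemieux–Johnson cleavage touches only the terminal alkene, avoids ozone or RuO4 that would attack the electron-rich arene, and the lutidine buffer protects the silylene.

**Step 5**
Reactants: 7
Product: 8 2-[(4R)-2,2-di-tert-butyl-4-isopropyl-6-methoxy-7-methyl-4H-1,3,2-benzodioxasilin-4-yl]acetic acid
Conditions: NaClO2, NaH2PO4, 2-methyl-2-butene, tBuOH/H2O, 0 °C → rt
Reagents that add atoms: sodium chlorite, [Na+].[O-]Cl=O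
Why: Pinnick oxidation is selective for the aldehyde, runs near pH 4 where di-tert-butylsilylene acetals hold, and the alkene scavenger removes HOCl before it can chlorinate the arene.

**Step 6**
Reactants: 8; 9 N-ethyl-N-nitrosourea
Product: 12 3-diazo-1-[(4R)-2,2-di-tert-butyl-4-isopropyl-6-methoxy-7-methyl-4H-1,3,2-benzodioxasilin-4-yl]butan-2-one (the O4/O6-bridged 2-diazo-5-aryl-6-methylheptan-3-one), via acid chloride 10 (not isolated), via diazoethane 11 (not isolated)
Conditions: (a) 8, 1-chloro-N,N,2-trimethylprop-1-en-1-amine (1.2 equiv), CH2Cl2, 0 °C; (b) 9, 40 % aq KOH/Et2O, 0 °C, ether layer dried over KOH (separate fire-polished vessel, shield); (c) 10 added to 11 (3 equiv), Et2O, −20 → 0 °C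
Reagents that add atoms: none
Why: This is acylation of a diazoalkane by an acid chloride (first stage of the Arndt–Eistert sequence), in which the α-chloroenamine makes the chloride without releasing acid and excess diazoethane both attacks the CH2–COCl carbonyl and scavenges HCl, the standard access to α-methyl α-diazoketones.

**Step 7**
Reactants: 12
Product: 14 (1R,4R)-4,6-(di-tert-butylsilanediyldioxy)-9-methoxydauca-5,7,9-trien-2-one (an 8a-methyl-3,8a-dihydroazulen-1(2H)-one), via norcaradiene 13 (not isolated)
Conditions: Cu(MeCN)4PF6 (5 mol %), 2,2'-(propane-2,2-diyl)bis(4-phenyl-4,5-dihydrooxazole) (6 mol %, the enantiomer that is matched to 12), NaBArF4 (6 mol %), CH2Cl2, 40 °C, 12 added by syringe pump; filtration through Et3N-deactivated neutral alumina, used at once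
Reagents that add atoms: none
Why: Loss of N2 gives an electrophilic copper carbene at C1 that adds suprafacially across the C5–C10 edge of the arene ([2+1] cycloaddition) to norcaradiene 13, whose disrotatory 6π electrocyclic opening breaks the old C5–C10 bond and gives cycloheptatriene 14. This is the intramolecular Buchner reaction of aryl-tethered α-diazoketones, known with copper(I)–bis(oxazoline) catalysts for α-methyl diazoketones that give 8a-methylazulenones, including substrates with a fully substituted benzylic carbon. The cyclopentanone closes through the C1–C5 bond of the cyclopropanation (five-atom chain C1–C2–C3–C4–C5), and the seven-membered ring arises by expansion of the six-membered ring when C1 ends up between C5 and C10 in the electrocyclic step. C1 is controlled by C4: the silylene holds O4 near the arene plane beside O6, so C3 and isopropyl point to opposite faces, the short tether reaches only one face, and because C2 and C4 must be cis on the cyclopropane the methyl group ends on the side of O4 (1R with 4R), so the handedness of the ligand can change the rate but not the sense. Site selectivity for C5–C10 over C5–C6 follows from the oxygen substituent and siladioxane ring at C6, and chemoselectivity over 1,2-hydride shift from the methyl group, insertion into the isopropyl methine C–H and ylide formation rests on the electron-rich arene, the cationic copper catalyst and the poor donor ability of silylated oxygen. The main danger is opening of the donor–acceptor norcaradiene, assisted by the C9 methoxy group, with rearomatisation to a 2-tetralone, so acid is excluded and 14 is carried on immediately.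

**Step 8**
Reactants: 14
Product: 15 C2 hydrazone of 14, (1R,4R)
Conditions: N2H4·H2O (10 equiv), Et3N, EtOH, 60 °C
Reagents that add atoms: hydrazine (as hydrate), NN
Why: Hydrazone formation at an α-quaternary cyclopentanone (the situation of 17-oxo steroids, which condense readily) runs in a basic medium that cannot trigger rearomatisation, should leave the methyl enol ether and the hindered silylene untouched, and removes the carbonyl acceptor that makes the norcaradiene tautomer labile.

**Step 9**
Reactants: 15
Product: 16 (1R,4R)-4,6-(di-tert-butylsilanediyldioxy)-9-methoxydauca-5,7,9-triene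
Conditions: KOtBu (3 equiv), tBuOH, DMSO, 23 °C, 15 added slowly
Reagents that add atoms: none
Why: In the room-temperature KOtBu/DMSO form of the Wolff–Kishner reduction N2 leaves from a diazenyl anion and C2 is protonated at once, so no C2 radical or cation that could rearrange the neighbouring triene is formed, and C1 and C4 are untouched.

**Step 10**
Reactants: 16
Product: 17 (1R,4R,5R)-4-hydroxy-9-methoxydauca-7,9-dien-6-one (trans-fused, H5 β)
Conditions: HF·pyridine, pyridine, THF, 0 °C → rt; NaHCO3 quench
Reagents that add atoms: none
Why: In this fluoride cleavage of the silylene without aqueous acid the enol O6–Si bond should break first and the enol then ketonises by protonation of C5 from the β face, because the α face carries the axial C1 methyl group and the still silylated O4, which gives the trans-fused ketone that is also the thermodynamic isomer (C6 trans to isopropyl, O4–H···O6 hydrogen bond), after which the second fluoride frees the tertiary alcohol and the C9 methyl enol ether stays.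

**Step 11**
Reactants: 17
Product: 19 (1R,4R,5S,6S)-4,6-dihydroxydauc-7-en-9-one, via methoxydiene diol 18 (not isolated)
Conditions: Me4NBH(OAc)3 (5 equiv), MeCN/AcOH 1:1, −30 → 0 °C; then 0.5 M aq HCl, THF, 0 °C
Reagents that add atoms: water, O
Why: In the Evans–Saksena hydroxyl-directed reduction the 4-OH exchanges onto boron and hydride is delivered intramolecularly to the α face of the only ketone, C6 (external hydride would come from the β face, away from the axial C1 methyl group), which sets 6S with O6 β, and dilute acid then hydrolyses the C9 methyl enol ether by protonation at C10, which is safe now that C4–O4 is no longer part of a vinylogous ketal.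

**Step 12**
Reactants: 20 vanillic acid
Product: 21 4-acetoxy-3-methoxybenzoic acid
Conditions: Ac2O, pyridine, rt; H2O work-up
Reagents that add atoms: acetic anhydride, CC(=O)OC(C)=O
Why: Phenol acetylation blocks self-condensation in the coupling, and any mixed anhydride at the carboxyl group is hydrolysed on work-up.

**Step 13**
Reactants: 19; 21
Product: 22 (1R,4R,5S,6S)-4-hydroxy-9-oxodauc-7-en-6-yl 4-acetoxy-3-methoxybenzoate
Conditions: DCC, DMAP, CH2Cl2, 0 °C → rt
Reagents that add atoms: none
Why: Steglich esterification should acylate only the secondary allylic 6-OH (the tertiary 4-OH is inert), as is usual for 4,6-dihydroxydaucanes with 4-acyloxybenzoic acids, and C6 keeps its configuration because its C–O bond is not touched.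

**Step 14**
Reactants: 22
Product: 23 (1R,4R,5S,6S,9R)-4,9-dihydroxydauc-7-en-6-yl 4-acetoxy-3-methoxybenzoate
Conditions: NaBH4, CeCl3·7H2O, MeOH, −78 °C
Reagents that add atoms: none
Why: Luche 1,2-reduction of the enone should take hydride from the β face, because the C1 methyl group is axial on the α face and 1,3 to C9 while the C6 ester is pseudo-equatorial, which places the new hydroxyl α (9R).

**Step 15**
Reactants: 23
Product: 24 target, (1R,4R,5S,6S,9R)-4,9-dihydroxydauc-7-en-6-yl 4-hydroxy-3-methoxybenzoate
Conditions: pyrrolidine (3 equiv), CH2Cl2, 0 °C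
Reagents that add atoms: none
Why: Aminolysis cleaves the activated aryl acetate far faster than the hindered alkyl benzoate and avoids alkoxide conditions that could move the acyl group.

**Compound list**
1 | 2,5-dimethoxytoluene | Cc1cc(OC)ccc1OC | starting material
2 | isobutyryl chloride | CC(C)C(Cl)=O | starting material
3 | 1-(2-hydroxy-5-methoxy-4-methylphenyl)-2-methylpropan-1-one | CC(C)C(=O)c1cc(OC)c(C)cc1O | intermediate
4 | (3aS,7aS)-2-allyl-1,3-bis(4-bromobenzyl)-2-chlorooctahydro-1H-1,3,2-benzodiazasilole | C=CC[Si]1(Cl)N(Cc2ccc(Br)cc2)[C@H]2CCCC[C@@H]2N1Cc1ccc(Br)cc1 | starting material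
5 | 2-[(3R)-3-hydroxy-2-methylhex-5-en-3-yl]-4-methoxy-5-methylphenol | C=CC[C@@](O)(C(C)C)c1cc(OC)c(C)cc1O | intermediate
6 | (4R)-4-allyl-2,2-di-tert-butyl-4-isopropyl-6-methoxy-7-methyl-4H-1,3,2-benzodioxasiline | C=CC[C@]1(C(C)C)O[Si](C(C)(C)C)(C(C)(C)C)Oc2cc(C)c(OC)cc21 | intermediate
7 | (4R)-benzodioxasilin-4-ylacetaldehyde (as in step 4) | O=CC[C@]1(C(C)C)O[Si](C(C)(C)C)(C(C)(C)C)Oc2cc(C)c(OC)cc21 | intermediate
8 | (4R)-benzodioxasilin-4-ylacetic acid (as in step 5) | OC(=O)C[C@]1(C(C)C)O[Si](C(C)(C)C)(C(C)(C)C)Oc2cc(C)c(OC)cc21 | intermediate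
9 | N-ethyl-N-nitrosourea | CCN(N=O)C(N)=O | starting material
10 | (4R)-benzodioxasilin-4-ylacetyl chloride | ClC(=O)C[C@]1(C(C)C)O[Si](C(C)(C)C)(C(C)(C)C)Oc2cc(C)c(OC)cc21 | intermediate
11 | diazoethane | CC=[N+]=[N-] | intermediate
12 | 3-diazo-1-[(4R)-benzodioxasilin-4-yl]butan-2-one (key-step precursor) | CC(=[N+]=[N-])C(=O)C[C@]1(C(C)C)O[Si](C(C)(C)C)(C(C)(C)C)Oc2cc(C)c(OC)cc21 | intermediate
13 | (1R,4R,5S,10S)-norcaradiene, cyclopropane C1–C5–C10, C1 methyl over the cyclohexadiene | COC1=C(C)C=C2O[Si](C(C)(C)C)(C(C)(C)C)O[C@@]3(C(C)C)CC(=O)[C@]4(C)[C@@H]1[C@]234 | intermediate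
14 | (1R,4R)-4,6-(di-tert-butylsilanediyldioxy)-9-methoxydauca-5,7,9-trien-2-one (key-step product) | COC1=C[C@@]2(C)C(=O)C[C@]3(C(C)C)O[Si](C(C)(C)C)(C(C)(C)C)OC(=C23)C=C1C | intermediate
15 | C2 hydrazone of 14, (1R,4R) | COC1=C[C@@]2(C)C(=NN)C[C@]3(C(C)C)O[Si](C(C)(C)C)(C(C)(C)C)OC(=C23)C=C1C | intermediate
16 | (1R,4R)-4,6-(di-tert-butylsilanediyldioxy)-9-methoxydauca-5,7,9-triene | COC1=C[C@@]2(C)CC[C@]3(C(C)C)O[Si](C(C)(C)C)(C(C)(C)C)OC(=C23)C=C1C | intermediate
17 | (1R,4R,5R)-4-hydroxy-9-methoxydauca-7,9-dien-6-one | O=C1C=C(C)C(OC)=C[C@@]2(C)CC[C@@](O)(C(C)C)[C@H]12 | intermediate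
18 | (1R,4R,5S,6S)-9-methoxydauca-7,9-diene-4,6-diol | O[C@H]1C=C(C)C(OC)=C[C@@]2(C)CC[C@@](O)(C(C)C)[C@H]12 | intermediate
19 | (1R,4R,5S,6S)-4,6-dihydroxydauc-7-en-9-one | O[C@H]1C=C(C)C(=O)C[C@@]2(C)CC[C@@](O)(C(C)C)[C@H]12 | intermediate
20 | vanillic acid | COc1cc(C(=O)O)ccc1O | starting material
21 | 4-acetoxy-3-methoxybenzoic acid | COc1cc(C(=O)O)ccc1OC(C)=O | intermediate
22 | (1R,4R,5S,6S)-4-hydroxy-9-oxodauc-7-en-6-yl 4-acetoxy-3-methoxybenzoate | COc1cc(C(=O)O[C@H]2C=C(C)C(=O)C[C@@]3(C)CC[C@@](O)(C(C)C)[C@H]23)ccc1OC(C)=O | intermediate
23 | (1R,4R,5S,6S,9R)-4,9-dihydroxydauc-7-en-6-yl 4-acetoxy-3-methoxybenzoate | COc1cc(C(=O)O[C@H]2C=C(C)[C@H](O)C[C@@]3(C)CC[C@@](O)(C(C)C)[C@H]23)ccc1OC(C)=O | intermediate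
24 | (1R,4R,5S,6S,9R)-4,9-dihydroxydauc-7-en-6-yl 4-hydroxy-3-methoxybenzoate | COc1cc(C(=O)O[C@H]2C=C(C)[C@H](O)C[C@@]3(C)CC[C@@](O)(C(C)C)[C@H]23)ccc1O | target

Total steps: 15. Longest linear sequence: 14 (steps 1–11 and 13–15; step 12 is a one-step side branch).

**Steps most likely to fail**

**1. Step 7.**
- **Process at risk:** the fully substituted carbene may escape by 1,2-hydride shift from its methyl group, or by insertion into the isopropyl methine C–H, before it reaches the arene. Arene attack may also end in opening of the donor–acceptor norcaradiene and rearomatisation.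
- **Fallback:** the methyl group is taken out of the carbene step and C1 is made quaternary by enolate alkylation. The fallback sets out from acid 8 through acid chloride 10. This is added to ethereal diazomethane to give the terminal diazoketone 1-diazo-3-[(4R)-2,2-di-tert-butyl-4-isopropyl-6-methoxy-7-methyl-4H-1,3,2-benzodioxasilin-4-yl]propan-2-one F1.
- Terminal diazoketones have no migrating β-hydrogen and are the best-behaved Buchner substrates. Rh2(OAc)4 in CH2Cl2 should therefore give, on the same clamped face, the C1–H analogue (1R,4R)-4,6-(di-tert-butylsilanediyldioxy)-9-methoxy-1-demethyldauca-5,7,9-trien-2-one F2.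
- KOtBu in THF/tBuOH with MeI should then form the more substituted, triene-conjugated enolate. Methylation at C1 should come from the α face, anti to the pseudo-axial isopropyl group. This comes back to the route at 14.

**2. Step 8 (together with step 9).**
- **Process at risk:** condensation at the neopentyl-type ketone may be slow. Base-induced loss of O4 by β-elimination, attack of hydrazine or alkoxide on the silyl enol ether, or rearomatisation could then overtake it.
- **Fallback:** enolate and palladium hydride chemistry replaces hydrazone chemistry. The fallback sets out from 14. KHMDS and N-(5-chloropyridin-2-yl)triflimide in THF at −78 °C give the enol triflate (1R,4S)-4,6-(di-tert-butylsilanediyldioxy)-9-methoxydauca-2,5,7,9-tetraen-2-yl triflate F3 (the C4 descriptor changes, the geometry does not).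
- The only possible enolate points to C3. The silylene ring holds C4–O4 away from good overlap with it, which should slow elimination.
- Pd(OAc)2, PPh3, HCO2H and Bu3N in DMF at 60 °C give the tetraene (1R,4S)-4,6-(di-tert-butylsilanediyldioxy)-9-methoxydauca-2,5,7,9-tetraene F4.
- Diimide (2-nitrobenzenesulfonylhydrazide, Et3N, rt) should reduce the cis-disubstituted cyclopentene bond much faster than the tri- and tetrasubstituted donor-bearing triene bonds. This comes back to the route at 16.

**3. Step 11.**
- **Process at risk:** ligand exchange at the hindered tertiary hydroxyl may be slow, so that no directed delivery takes place. Hydride may be transferred to the conjugated system. The C9 enol ether may be protonated early in acetic acid, followed by ionic reduction.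
- **Fallback:** the hydride is bound covalently to O4. The fallback sets out from 17. Chlorodiisopropylsilane, imidazole and DMAP in CH2Cl2 give the hydridosilyl ether (1R,4R,5R)-4-(diisopropylsilyloxy)-9-methoxydauca-7,9-dien-6-one F5.
- Catalytic SnCl4 in CH2Cl2 at −78 °C triggers intramolecular hydrosilylation of the β-silyloxy ketone, a known route to anti-1,3-diols, from the α face. The product is the cyclic (1R,4R,5S,6S)-4,6-(diisopropylsilanediyldioxy)-9-methoxydauca-7,9-diene F6.
- Aqueous HF in MeCN then cleaves the silylene and hydrolyses the C9 enol ether. This comes back to the route at 19.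

**Further compounds**
F1 | step 7 | 1-diazo-3-[(4R)-2,2-di-tert-butyl-4-isopropyl-6-methoxy-7-methyl-4H-1,3,2-benzodioxasilin-4-yl]propan-2-one | [N-]=[N+]=CC(=O)C[C@]1(C(C)C)O[Si](C(C)(C)C)(C(C)(C)C)Oc2cc(C)c(OC)cc21
F2 | step 7 | (1R,4R)-4,6-(di-tert-butylsilanediyldioxy)-9-methoxy-1-demethyldauca-5,7,9-trien-2-one | COC1=C[C@H]2C(=O)C[C@]3(C(C)C)O[Si](C(C)(C)C)(C(C)(C)C)OC(=C23)C=C1C
F3 | step 8 | (1R,4S)-4,6-(di-tert-butylsilanediyldioxy)-9-methoxydauca-2,5,7,9-tetraen-2-yl triflate | COC1=C[C@@]2(C)C(OS(=O)(=O)C(F)(F)F)=C[C@]3(C(C)C)O[Si](C(C)(C)C)(C(C)(C)C)OC(=C23)C=C1C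
F4 | step 8 | (1R,4S)-4,6-(di-tert-butylsilanediyldioxy)-9-methoxydauca-2,5,7,9-tetraene | COC1=C[C@@]2(C)C=C[C@]3(C(C)C)O[Si](C(C)(C)C)(C(C)(C)C)OC(=C23)C=C1C
F5 | step 11 | (1R,4R,5R)-4-(diisopropylsilyloxy)-9-methoxydauca-7,9-dien-6-one | O=C1C=C(C)C(OC)=C[C@@]2(C)CC[C@@](O[SiH](C(C)C)C(C)C)(C(C)C)[C@H]12
F6 | step 11 | (1R,4R,5S,6S)-4,6-(diisopropylsilanediyldioxy)-9-methoxydauca-7,9-diene | COC1=C[C@@]2(C)CC[C@]3(C(C)C)O[Si](C(C)C)(C(C)C)O[C@@H](C=C1C)[C@H]23
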